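The data were computed with made-up constants; noise was put on by code.

One millimole per litre of coupling partner turns, by the overall equation, into one millimole per litre of target, and I reckoned Wednesday's flask in that unit.

| flask | starting material | coupling partner | free catalyst | time |
|---|---|---|---|---|
| Friday's | 100 mM | 80.0 mM | 0.500 mM |  |
| Thursday's | 40.0 mM | 20.0 mM | 0.500 mM |  |
| Sunday's | 100 mM | 80.0 mM | 1.50 mM |  |
| Monday's | 150 mM | 80.0 mM | 0.500 mM |  |
| Wednesday's | 100 mM | 16.0 mM | 0.500 mM | 11 min |

| run | time / min | [target] / mM |
|---|---|---|
| Friday's run | 1.4 | 7.6 |
| Friday's run | 2.8 | 15.2 |
| Friday's run | 4.1 | 19.9 |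
| Friday's run | 5.5 | 24.6 |
| Friday's run | 6.9 | 28.0 |
| Friday's run | 8.2 | 28.9 |
| Friday's run | 9.6 | 30.9 |
| Friday's run | 11 | 30.6 |
| Thursday's run | 1.4 | 2.6 |
| Thursday's run | 2.8 | 4.7 |
| Thursday's run | 4.1 | 6.4 |
| Thursday's run | 5.5 | 8.5 |
| Thursday's run | 6.9 | 9.3 |
| Thursday's run | 8.2 | 10.4 |
| Thursday's run | 9.6 | 10.2 |
| Thursday's run | 11 | 11.7 |
| Sunday's run | 1.4 | 19.0 |
| Sunday's run | 2.8 | 33.4 |
| Sunday's run | 4.1 | 40.0 |
| Sunday's run | 5.5 | 43.9 |
| Sunday's run | 6.9 | 43.5 |
| Sunday's run | 8.2 | 44.9 |
| Sunday's run | 9.6 | 44.9 |
| Sunday's run | 11 | 45.2 |
| Monday's run | 1.4 | 9.6 |
| Monday's run | 2.8 | 20.9 |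
| Monday's run | 4.1 | 29.7 |
| Monday's run | 5.5 | 34.6 |
| Monday's run | 6.9 | 38.2 |
| Monday's run | 8.2 | 38.1 |
| Monday's run | 9.6 | 38.7 |
| Monday's run | 11 | 40.3 |

(each reading ± 0.5 mM)

- Overall: starting material + coupling partner -> target, with free catalyst as catalyst.
- Constant volume, constant temperature.
- What is held in complexes is read along with the free species.
- "The second partner" is coupling partner.
- An order is taken over about fifteen percent of the charge, up and down.

* how the opening rate goes with [coupling partner] round the charge of the Friday's run: the exponent of the rate at two percent of starting material gone to target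
* how the opening rate goes with [free catalyst] round the charge of the Friday's run: the exponent of the rate at two percent of starting material gone to target
* target in the Wednesday's run at 11 min, as a share of the starting material charged

Wednesday's flask holds less coupling partner than starting material, so coupling partner is the limiting reagent and its charge sets a ceiling on the target, counted as a share of the starting material. I wrote the balance in fractions of the charge:

ceiling = 16.0 mM / 100 mM = 16.0%

target share = ceiling × partner share

I then asked which of the given numbers had to be known well. The time asked, 11 min, is the time of Thursday's last reading, so I needed no step across times. The catalyst charge matches Friday's and Thursday's, so I needed no step across catalyst charges. An error in either charge would move the ceiling in proportion, but those charges are given, not read. What remained unknown was the partner share, which multiplies the ceiling directly.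

Thursday's last reading, at 11 min, gives a partner share of 58.5%, the partner share being the target as a share of the coupling partner charged. Friday's reads 38.2%, lower than Thursday's, and Friday's flask was charged with more coupling partner. Thursday's charge of coupling partner lies nearer to Wednesday's than Friday's does, so I took its share:

16.0% × 58.5% = 9.36%

That was my own low estimate, with the ceiling as the high end.

The forecast differed from mine. It gave 13%, between 10.5% and 15%, holding that the partner is “largely used before the catalyst dies”. It put the order in coupling partner at 0.15 and the order in free catalyst at 0.95.

The flask gave an order of 0.45 in coupling partner, 0.91 in free catalyst, and 10.9% of target.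

free catalyst + starting material → catalyst-substrate complex (1446 L mol⁻¹ min⁻¹); catalyst-substrate complex + coupling partner → loaded catalyst (316.8 L mol⁻¹ min⁻¹); loaded catalyst → target + free catalyst (17.04 min⁻¹); starting material + coupling partner + target → 2 target (84.00 L² mol⁻² min⁻¹); target + coupling partner → side product (5.052 L mol⁻¹ min⁻¹) The forecast's order in coupling partner stood at a third of the result, while its other two numbers fell inside their ranges. The scheme holds a step in which target and coupling partner go to side product. Wednesday's partner share at 11 min comes to 68.1%, above Thursday's. On Sunday's flask the ceiling is 80.0%, so Thursday's partner share puts the target at 46.8% of the starting material, and Sunday's reading at 11 min is 45.2%.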